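**Plan**

- Retrosynthesis: the sixteen benzyl ethers come off last. The two upper interflavan bonds (C4–C8) are cut one after the other, back to dimer 13 and the C4 electrophile 3. In the terminal unit, after a hydroxyl is put back on C4, the ring C bonds C4–C4a and O1–C2 are cut together. This leaves an epicatechin carrying a 2,4-bis(benzyloxy)-6-hydroxyphenyl cap at C4 (5) and a cis-epoxy aldehyde (10).
- Enabling feature: ring A of the terminal unit is a phloroglucinol ring. Its C4a is ortho to the phenolic O1 on C8a and ortho/para to the C5 and C7 oxygens, so O1–C8a–C4a is a 1,3-C,O-bis-nucleophile. C4 and C2 are 1,3-related and C2 is benzylic to the electron-rich catechol ring B, so an aldehyde (C4) next to a benzylic epoxide (C3–C2) is the matching bis-electrophile.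
- Forward: benzylate (−)-epicatechin, oxidise C4, cap with 3,5-bis(benzyloxy)phenol. The epoxy aldehyde is made in three steps. The annulation builds ring C of the terminal unit on the cap (C4–C4a first, then O1–C2). The helper C4–OH is removed by ionic hydrogenation, followed by two cationic chain extensions at C8 of the top unit and then hydrogenolysis.
- Stereochemistry: the three upper units come from (−)-epicatechin. Each interflavan bond forms 4β, anti to the C3 hydroxyl. C2 and C3 of the terminal unit come from one Jacobsen epoxidation (C3 retained, C2 inverted in the ring closure, giving the 2,3-cis 2R,3R unit).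
- Regiochemistry of the lowest 4→8 linkage: only the phenol oxygen next to the interflavan carbon is free, so ring C can close only there.

Key step: step 7

Remark on the chemistry: the carbinol carbon C4 of the new unit in 11 and 12 is expected as a mixture of epimers and is written without configuration; step 8 removes this centre.

**Step 1**
Reactants: 1 (−)-epicatechin
Product: 2 5,7,3',4'-tetra-O-benzyl-(−)-epicatechin
Conditions: BnBr (4.4 equiv), K2CO3, DMF, 0 °C to rt
Reagents that add atoms: benzyl bromide, BrCc1ccccc1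
Why: Williamson etherification should take the four phenols (far more acidic than the C3 alcohol) and touches no stereocentre.

**Step 2**
Reactants: 2 5,7,3',4'-tetra-O-benzyl-(−)-epicatechin
Product: 3 4β-(2-ethoxyethoxy)-5,7,3',4'-tetra-O-benzyl-(−)-epicatechin
Conditions: DDQ (2 equiv), 2-ethoxyethanol (5 equiv), CH2Cl2, rt
Reagents that add atoms: 2-ethoxyethanol, CCOCCO
Why: DDQ benzylic oxidation (hydride abstraction at C4 of the electron-rich ring A) should give a quinone-methide cation that the alcohol traps anti to the C3 hydroxyl, setting the 4β centre.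

**Step 3**
Reactants: 3 4β-(2-ethoxyethoxy)-5,7,3',4'-tetra-O-benzyl-(−)-epicatechin; 4 3,5-bis(benzyloxy)phenol
Product: 5 4β-[2,4-bis(benzyloxy)-6-hydroxyphenyl]-5,7,3',4'-tetra-O-benzyl-(−)-epicatechin
Conditions: Me3SiOTf (0.2 equiv), 4 (4 equiv), CH2Cl2, −78 °C
Reagents that add atoms: none
Why: Lewis-acid Friedel–Crafts alkylation by the C4 cation should occur anti to the C3 hydroxyl (4β) and at the phenol carbon flanked by OH and one benzyloxy group instead of the carbon between two benzyloxy groups, the same steric preference that favours C8 over C6 in benzylated flavans.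

**Step 4**
Reactants: 6 3,4-bis(benzyloxy)benzaldehyde; 7 ethyl 2-(diphenoxyphosphoryl)acetate
Product: 8 ethyl (Z)-3-[3,4-bis(benzyloxy)phenyl]prop-2-enoate
Conditions: NaH, THF, −78 to −20 °C
Reagents that add atoms: none
Why: Ando variant of the Horner–Wadsworth–Emmons olefination, in which the electron-poor aryloxy groups on phosphorus make elimination fast and kinetic, should give the Z ester.

**Step 5**
Reactants: 8 ethyl (Z)-3-[3,4-bis(benzyloxy)phenyl]prop-2-enoate
Product: 9 ethyl (2S,3S)-3-[3,4-bis(benzyloxy)phenyl]oxirane-2-carboxylate (cis)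
Conditions: (S,S)-N,N'-bis(3,5-di-tert-butylsalicylidene)-1,2-cyclohexanediaminomanganese chloride [(S,S)-(salen)MnCl, 5 mol %], 4-phenylpyridine N-oxide, aq NaOCl (pH 11.3), CH2Cl2, 4 °C
Reagents that add atoms: sodium hypochlorite, [Na+].[O-]Cl
Why: Jacobsen epoxidation of a cis-disubstituted conjugated alkene should set both centres under catalyst control, the (S,S) catalyst being the mirror image of the one that gives the (2R,3R) glycidate from cis-ethyl cinnamate.

**Step 6**
Reactants: 9 ethyl (2S,3S)-3-[3,4-bis(benzyloxy)phenyl]oxirane-2-carboxylate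
Product: 10 (2S,3S)-3-[3,4-bis(benzyloxy)phenyl]oxirane-2-carbaldehyde (cis)
Conditions: iBu2AlH (1.05 equiv), toluene, −78 °C; MeOH, then aq potassium sodium tartrate; used crude
Reagents that add atoms: none
Why: Partial ester reduction with iBu2AlH should stop at the aluminium hemiacetal until quench and leaves the two epoxide centres untouched, since an oxiranyl aldehyde does not enolise readily.

**Step 7**
Reactants: 5 4β-[2,4-bis(benzyloxy)-6-hydroxyphenyl]-5,7,3',4'-tetra-O-benzyl-(−)-epicatechin; 10 (2S,3S)-3-[3,4-bis(benzyloxy)phenyl]oxirane-2-carbaldehyde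
Product: 12 octa-O-benzyl epicatechin-(4β→8)-4-hydroxyepicatechin (lower unit a 2,3-cis-flavan-3,4-diol; C4 epimers), via ortho-hydroxyalkylated epoxy carbinol 11 (not isolated)
Conditions: Bu2Mg (1.0 equiv), toluene, 0 °C to rt; then 10 (1.5 equiv), CH2Cl2, −20 °C to rt, then 40 °C; aqueous work-up
Reagents that add atoms: none
Why: Proposed new method: the halide-free magnesium phenoxide of 5 (the neighbouring C3 alkoxide completes the chelate) should bind the aldehyde of 10 and deliver it through a cyclic six-membered transition state to the only free carbon ortho to the phenoxide oxygen, forming C4–C4a and the magnesium alkoxide 11, after which the ring A phenoxide oxygen opens the magnesium-activated epoxide at its benzylic carbon, forming O1–C2. The closest known reactions are the ortho-specific hydroxyalkylation of magnesium phenoxides with α-oxygenated aldehydes (Casiraghi type) and the cyclisation of 2-(3-aryloxiranylmethyl)phenols to flavan-3-ols; joining them in one flask on an epoxy aldehyde is the new element. Ring C closes in the 6-endo-tet mode, preferred to 5-exo attack at C3 because cleavage of the C2–O bond is assisted by the electron-rich ring B. C3 keeps the configuration of the epoxide (its oxygen becomes the 3-OH) and C2 is set by inversion, so the cis-(2S,3S)-epoxide should give the 2,3-cis (2R,3R) unit, while the C4 carbinol centre is not controlled and is removed in step 8. The step needs C- over O-attack and 4→8 over 4→6 ring fusion, both secured because the magnesium chelate directs the aldehyde to the ortho carbon and the only free phenol oxygen is the one beside the interflavan carbon, the carbon between the two benzyloxy groups having no oxygen that could close the ring. It also needs inversion instead of ionisation at C2, for which the non-acidic, halide-free medium is chosen.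

**Step 8**
Reactants: 12 octa-O-benzyl epicatechin-(4β→8)-4-hydroxyepicatechin
Product: 13 octa-O-benzyl epicatechin-(4β→8)-epicatechin
Conditions: Et3SiH (10 equiv), BF3·OEt2 (0.2 equiv), CH2Cl2, −78 to −40 °C
Reagents that add atoms: none
Why: Ionic hydrogenation should ionise only the doubly oxygen-activated benzylic C4 alcohol (the same cation used for interflavan coupling) and reduce it with silane hydride, erasing the undefined centre while the non-benzylic 3-hydroxyls and the interflavan bond stay intact at low temperature.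

**Step 9**
Reactants: 13 octa-O-benzyl epicatechin-(4β→8)-epicatechin; 3 4β-(2-ethoxyethoxy)-5,7,3',4'-tetra-O-benzyl-(−)-epicatechin
Product: 14 dodeca-O-benzyl epicatechin-(4β→8)-epicatechin-(4β→8)-epicatechin
Conditions: Me3SiOTf (0.1 equiv), CH2Cl2, −78 °C; 13 in 3-fold excess, recovered
Reagents that add atoms: none
Why: Lewis-acid Friedel–Crafts interflavan coupling should place the C4 cation on C8 of the top unit (the only ring A carbon not flanked by two benzyloxy groups) and anti to the C3 hydroxyl, setting the new 4β centre.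

**Step 10**
Reactants: 14 dodeca-O-benzyl epicatechin-(4β→8)-epicatechin-(4β→8)-epicatechin; 3 4β-(2-ethoxyethoxy)-5,7,3',4'-tetra-O-benzyl-(−)-epicatechin
Product: 15 hexadeca-O-benzyl epicatechin-(4β→8)-epicatechin-(4β→8)-epicatechin-(4β→8)-epicatechin (benzyl-protected target tetramer)
Conditions: Me3SiOTf (0.1 equiv), CH2Cl2, −78 °C; 14 in 2.5-fold excess, recovered
Reagents that add atoms: none
Why: The same Friedel–Crafts interflavan coupling should extend the chain at C8 of the top unit with 4β selectivity anti to the C3 hydroxyl.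

**Step 11**
Reactants: 15 hexadeca-O-benzyl epicatechin-(4β→8)-epicatechin-(4β→8)-epicatechin-(4β→8)-epicatechin
Product: 16 epicatechin-(4β→8)-epicatechin-(4β→8)-epicatechin-(4β→8)-epicatechin (the target tetramer)
Conditions: H2 (1 atm), Pd(OH)2/C, THF/MeOH/H2O, rt
Reagents that add atoms: none
Why: Hydrogenolysis of the sixteen aryl benzyl ethers under neutral conditions should leave the acid-sensitive interflavan bonds and all eleven stereocentres untouched.

**Compound list**

1 | (−)-epicatechin | Oc1cc(O)c2c(c1)O[C@H](c1ccc(O)c(O)c1)[C@H](O)C2 | starting material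
2 | 5,7,3',4'-tetra-O-benzyl-(−)-epicatechin | c3ccccc3COc1cc(OCc3ccccc3)c2c(c1)O[C@H](c1ccc(OCc3ccccc3)c(OCc3ccccc3)c1)[C@H](O)C2 | intermediate
3 | 4β-(2-ethoxyethoxy)-5,7,3',4'-tetra-O-benzyl-(−)-epicatechin | c3ccccc3COc1cc(OCc3ccccc3)c2c(c1)O[C@H](c1ccc(OCc3ccccc3)c(OCc3ccccc3)c1)[C@H](O)[C@H]2OCCOCC | intermediate
4 | 3,5-bis(benzyloxy)phenol | Oc1cc(OCc2ccccc2)cc(OCc2ccccc2)c1 | starting material
5 | 4β-[2,4-bis(benzyloxy)-6-hydroxyphenyl]-5,7,3',4'-tetra-O-benzyl-(−)-epicatechin | c3ccccc3COc1cc(OCc3ccccc3)c2c(c1)O[C@H](c1ccc(OCc3ccccc3)c(OCc3ccccc3)c1)[C@H](O)[C@H]2c1c(OCc3ccccc3)cc(OCc3ccccc3)cc1O | intermediate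
6 | 3,4-bis(benzyloxy)benzaldehyde | O=Cc1ccc(OCc2ccccc2)c(OCc2ccccc2)c1 | starting material
7 | ethyl 2-(diphenoxyphosphoryl)acetate | CCOC(=O)CP(=O)(Oc1ccccc1)Oc1ccccc1 | starting material
8 | ethyl (Z)-3-[3,4-bis(benzyloxy)phenyl]prop-2-enoate | CCOC(=O)/C=C\c1ccc(OCc2ccccc2)c(OCc2ccccc2)c1 | intermediate
9 | ethyl (2S,3S)-3-[3,4-bis(benzyloxy)phenyl]oxirane-2-carboxylate | CCOC(=O)[C@H]1O[C@H]1c1ccc(OCc2ccccc2)c(OCc2ccccc2)c1 | intermediate
10 | (2S,3S)-3-[3,4-bis(benzyloxy)phenyl]oxirane-2-carbaldehyde | O=C[C@H]1O[C@H]1c1ccc(OCc2ccccc2)c(OCc2ccccc2)c1 | intermediate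
11 | compound 5 carrying, at the free carbon ortho to its phenol, a CH(OH) group bonded to the intact cis-epoxide of 10 (carbinol epimers) | c3ccccc3COc1cc(OCc3ccccc3)c2c(c1)O[C@H](c1ccc(OCc3ccccc3)c(OCc3ccccc3)c1)[C@H](O)[C@H]2c1c(OCc3ccccc3)cc(OCc3ccccc3)c(C(O)[C@H]4O[C@H]4c4ccc(OCc3ccccc3)c(OCc3ccccc3)c4)c1O | intermediate (not isolated)
12 | octa-O-benzyl epicatechin-(4β→8)-4-hydroxyepicatechin (lower unit 2R,3R; C4 epimers) | c3ccccc3COc1cc(OCc3ccccc3)c2c(c1)O[C@H](c1ccc(OCc3ccccc3)c(OCc3ccccc3)c1)[C@H](O)[C@H]2c1c(OCc3ccccc3)cc(OCc3ccccc3)c2c1O[C@H](c1ccc(OCc3ccccc3)c(OCc3ccccc3)c1)[C@H](O)C2O | intermediate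
13 | octa-O-benzyl epicatechin-(4β→8)-epicatechin | c3ccccc3COc1cc(OCc3ccccc3)c2c(c1)O[C@H](c1ccc(OCc3ccccc3)c(OCc3ccccc3)c1)[C@H](O)[C@H]2c1c(OCc3ccccc3)cc(OCc3ccccc3)c2c1O[C@H](c1ccc(OCc3ccccc3)c(OCc3ccccc3)c1)[C@H](O)C2 | intermediate
14 | dodeca-O-benzyl epicatechin-(4β→8)-epicatechin-(4β→8)-epicatechin | c3ccccc3COc1cc(OCc3ccccc3)c2c(c1)O[C@H](c1ccc(OCc3ccccc3)c(OCc3ccccc3)c1)[C@H](O)[C@H]2c1c(OCc3ccccc3)cc(OCc3ccccc3)c2c1O[C@H](c1ccc(OCc3ccccc3)c(OCc3ccccc3)c1)[C@H](O)[C@H]2c1c(OCc3ccccc3)cc(OCc3ccccc3)c2c1O[C@H](c1ccc(OCc3ccccc3)c(OCc3ccccc3)c1)[C@H](O)C2 | intermediate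
15 | hexadeca-O-benzyl epicatechin-(4β→8)-epicatechin-(4β→8)-epicatechin-(4β→8)-epicatechin | c3ccccc3COc1cc(OCc3ccccc3)c2c(c1)O[C@H](c1ccc(OCc3ccccc3)c(OCc3ccccc3)c1)[C@H](O)[C@H]2c1c(OCc3ccccc3)cc(OCc3ccccc3)c2c1O[C@H](c1ccc(OCc3ccccc3)c(OCc3ccccc3)c1)[C@H](O)[C@H]2c1c(OCc3ccccc3)cc(OCc3ccccc3)c2c1O[C@H](c1ccc(OCc3ccccc3)c(OCc3ccccc3)c1)[C@H](O)[C@H]2c1c(OCc3ccccc3)cc(OCc3ccccc3)c2c1O[C@H](c1ccc(OCc3ccccc3)c(OCc3ccccc3)c1)[C@H](O)C2 | intermediate
16 | epicatechin-(4β→8)-epicatechin-(4β→8)-epicatechin-(4β→8)-epicatechin | Oc1cc(O)c2c(c1)O[C@H](c1ccc(O)c(O)c1)[C@H](O)[C@H]2c1c(O)cc(O)c2c1O[C@H](c1ccc(O)c(O)c1)[C@H](O)[C@H]2c1c(O)cc(O)c2c1O[C@H](c1ccc(O)c(O)c1)[C@H](O)[C@H]2c1c(O)cc(O)c2c1O[C@H](c1ccc(O)c(O)c1)[C@H](O)C2 | target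

**Step count and risks**

Total step count: 11. Longest linear sequence: 8 steps (1, 2, 3, 7, 8, 9, 10, 11).

Steps most likely to fail:

1. Step 7. The benzylic epoxide carbon may ionise before the phenoxide closes the ring, so that inversion at C2 is lost and the 2,3-trans unit forms. The ring may also close 5-exo at C3, or the epoxide may migrate in the alkoxide 11 (Payne-type shift). Fallback: it sets out from 2 and 3 and comes back at 13. The terminal unit is introduced intact by the known Me3SiOTf-catalysed Friedel–Crafts coupling of electrophile 3 with an excess of 2 (about 4 equiv, CH2Cl2, −78 °C), which should give 13 directly and replaces steps 3 to 8. This detour makes no compound outside the list (F0).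

2. Step 5. Bond rotation in the stepwise oxygen transfer to the electron-rich cis-cinnamate may give trans-epoxide, and enantioselection may be incomplete. Fallback: it sets out from 8 and comes back at 10, replacing steps 5 and 6. Reduction of 8 with iBu2AlH (2.2 equiv, CH2Cl2, −78 °C) should give (Z)-3-[3,4-bis(benzyloxy)phenyl]prop-2-en-1-ol F1. Sharpless epoxidation, which is stereospecific for alkene geometry (Ti(OiPr)4, D-(−)-diisopropyl tartrate, tBuOOH, 4 Å molecular sieves, CH2Cl2, −20 °C), should give [(2R,3S)-3-[3,4-bis(benzyloxy)phenyl]oxiran-2-yl]methanol F2. Parikh–Doering oxidation (SO3·pyridine, DMSO, iPr2NEt, 0 °C) should then return aldehyde 10.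

3. Step 10. The tetramer may react further with the electrophile, attack may occur at C6 positions, and 3 may self-condense as the nucleophile becomes more hindered. Fallback: it sets out from 3 and 13 and comes back at 15, replacing steps 9 and 10 by a two-plus-two union. Self-condensation of 3 (Zn(OTf)2, CH2Cl2, rt, stopped at partial conversion) should give the dimeric electrophile 4β-(2-ethoxyethoxy)-octa-O-benzyl epicatechin-(4β→8)-epicatechin F3. Its equimolar coupling with 13 (AgOTf, CH2Cl2, rt) should give 15.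

**Further compounds**

F0 | step 7 | none | none
F1 | step 5 | (Z)-3-[3,4-bis(benzyloxy)phenyl]prop-2-en-1-ol | OC/C=C\c1ccc(OCc2ccccc2)c(OCc2ccccc2)c1
F2 | step 5 | [(2R,3S)-3-[3,4-bis(benzyloxy)phenyl]oxiran-2-yl]methanol | OC[C@H]1O[C@H]1c1ccc(OCc2ccccc2)c(OCc2ccccc2)c1
F3 | step 10 | 4β-(2-ethoxyethoxy)-octa-O-benzyl epicatechin-(4β→8)-epicatechin (leaving group on the lower unit) | c3ccccc3COc1cc(OCc3ccccc3)c2c(c1)O[C@H](c1ccc(OCc3ccccc3)c(OCc3ccccc3)c1)[C@H](O)[C@H]2c1c(OCc3ccccc3)cc(OCc3ccccc3)c2c1O[C@H](c1ccc(OCc3ccccc3)c(OCc3ccccc3)c1)[C@H](O)[C@H]2OCCOCC
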